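The earlier runs and the new flask are simulated for substances that don't exist, and the scatter is random.

Slowness lets us reckon this flask on paper: in the dawn run the dormant form falls from 60.7% (mean of the first two readings) to just 50.7% by 40.0 min.

in all of them: substrate 29 mM
- dawn: reagent 0.87 equiv (fed, over 50 min); run made earlier
- autumn: reagent 2 equiv (fed, over 50 min); run made earlier
- flask: reagent 1.30 equiv (fed, over 50 min); time 50 min

| run | time / min | mono adduct / % | idle adduct / % | dormant form / % |
|---|---|---|---|---|
| dawn | 3.00 | 0.2 | 0.8 | 58.9 |
| dawn | 8.00 | 1.5 | 0 | 62.4 |
| dawn | 15.0 | 2.3 | 1.2 | 59.4 |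
| dawn | 40.0 | 15.8 | 8.5 | 50.7 |
| autumn | 10.0 | 2.8 | 2.1 | 60.0 |
| autumn | 20.0 | 9.8 | 4.1 | 55.9 |
| autumn | 30.0 | 22.4 | 9.4 | 47.6 |
| autumn | 40.0 | 33.7 | 10.8 | 40.6 |

(standard deviation of a reading: 1 percentage point)

- the mono adduct in the flask at 50 min, as a percentage of the substrate charged
- the idle adduct in the flask at 50 min, as a percentage of the substrate charged
- the dormant form in the flask at 50 min, as a percentage of the substrate charged
- the substrate in the flask at 50 min, as a percentage of the substrate charged
- concentration of reagent at 50 min, in mM

- in percentages every species weighs as the substrate in it: one idle adduct counts as two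
- for mono adduct the idle adduct is counted in
- in an amount of mono adduct, one idle adduct counts as one mono adduct

We go to logarithms. Take the reagent exposure: the concentration of reagent summed over the minutes, counted as fed with none used, so it grows with the square of time. The autumn run has 928 mM·min of it at 40.0 min, and its dormant form has reached 40.6%. So one power of ten in dormant form costs 5320 mM·min, our decade exposure, a pseudo-first-order fall with exposure standing in for time. The dawn run, read alike, gives 5190 mM·min.

The new flask reaches 943 mM·min at 50 min, about the same as the autumn run at 40.0 min, so we expect 40.3% dormant form.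

The forecast, reached by “Stepping the 2.6 %/min feed by hand”, says 32% mono adduct, 11.7% idle adduct, 41% dormant form, 21% substrate and 28.4 mM reagent.

The flask gives 32.3%, 11.0%, 39.6%, 22.2% and 28.1 mM, in that order.

    substrate + reagent → mono adduct (k = 1.50 /M/min)
    reagent + mono adduct → bis adduct (k = 0.0340 /M/min)
    reagent + bis adduct ⇌ triple product (K = 6.90 /M, k = 2.20 /M/min)
    substrate ⇌ dormant form (K = 1.70, k = 0.620 /min)
    substrate + mono adduct ⇌ idle adduct, settled at all times (K = 32.0 /M)

The dormant form in the new flask lies 0.70 percentage points below our figure, which was itself built on readings that scatter by 1 point. Substrate and dormant form relax into each other with a half-life of 0.704 min, far shorter than the 50 min of the run. Read back from this flask, the decade exposure is 5084 mM·min.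

The neighbour flask with 3.20 equiv of reagent reaches 2320 mM·min, so our decade exposure gives 22.2% dormant form. Computed, that neighbour flask holds 21.9% dormant form.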